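Numbering (daucane): ring A = C1 (quaternary, CH3), C2 (CHOH), C3, C4 (C(OH)iPr), C5 (fusion CH); ring B = C1, C5, C6 (ester carbinol), C7, C8(CH3)=C9, C10; β = face of the C1 methyl group.
Cuts, in retrosynthetic order: acyl–O6; H–C6 (back to the ketone); O4–C4 together with H–C5 (back through a temporary isoxazoline, ring C, to the C4=C5 enone); C5–C6 (opens ring B); the isopropyl carbons at C4; C1–C10.
Forward: ring A is bought as 2-methylcyclopentane-1,3-dione and the C6–C10 chain as a (Z)-enynol. Ring B is closed at C5–C6 by an alkenylchromium–aldehyde coupling, then ring C is put on and taken off again.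
Enabling feature: C5 lies between quaternary C1 and C4, so the C5 ketone gives a single enol triflate, and its C5–metal σ bond lies in the plane of ring A. The short (Z)-C8=C9 tether could reach a π face of C5 only from the C10 side (cis fusion), so closing on the σ bond lets ring B form while C5 stays trigonal.
Stereochemistry: C1 and C2 come from one catalyst-controlled desymmetrising reduction. C4 comes from the twist that C10 imposes on ring B (oxime O held over the β face). C5 comes from the obligatory cis fusion of rings A and C, which equals a trans A/B fusion. C6 comes from hydride delivery by the C4 hydroxyl.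

Key step: step 10

Assumption: compounds 1, 5 and 26 are taken as commercial; α and β refer to the faces defined in the first line.

Step 1
Reactants: 1 (Z)-3-methylpent-2-en-4-yn-1-ol
Product: 3 (Z)-3-methyl-5-(trimethylsilyl)pent-2-en-4-yn-1-ol, via bis-silyl compound 2 (not isolated)
Conditions: EtMgBr (2.2 equiv), THF, 0 °C to rt; Me3SiCl (2.2 equiv); then 1 M H2SO4, rt
Reagents that add atoms: chlorotrimethylsilane, C[Si](C)(C)Cl
Why: Double deprotonation (O–H and alkyne C–H), double silylation and acid hydrolysis of the labile O–Si bond is the standard C-silylation of an enynol, it masks the acidic alkyne hydrogen for steps 6 and 7, and the (Z)-alkene bought with 1 is not touched.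

Step 2
Reactants: 3 (Z)-3-methyl-5-(trimethylsilyl)pent-2-en-4-yn-1-ol
Product: 4 [(Z)-5-bromo-3-methylpent-3-en-1-yn-1-yl]trimethylsilane
Conditions: CBr4, PPh3, CH2Cl2, 0 °C
Reagents that add atoms: carbon tetrabromide, BrC(Br)(Br)Br
Why: The Appel reaction replaces the primary allylic hydroxyl by bromide through SN2 attack on the oxyphosphonium salt under neutral conditions, so the (Z)-geometry should be kept.

Step 3
Reactants: 4 [(Z)-5-bromo-3-methylpent-3-en-1-yn-1-yl]trimethylsilane; 5 2-methylcyclopentane-1,3-dione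
Product: 6 2-methyl-2-[(Z)-3-methyl-5-(trimethylsilyl)pent-2-en-4-yn-1-yl]cyclopentane-1,3-dione
Conditions: NaOH (1.0 equiv), H2O/THF, rt
Reagents that add atoms: none
Why: C-alkylation of the sodium enolate of the acidic 1,3-dione with a reactive allylic bromide (SN2) builds C1 as a prochiral quaternary carbon and, unlike a π-allyl route, cannot scramble the (Z)-alkene, while one equivalent of base leaves no free hydroxide to attack the alkynylsilane.

Step 4
Reactants: 6 2-methyl-2-[(Z)-3-methyl-5-(trimethylsilyl)pent-2-en-4-yn-1-yl]cyclopentane-1,3-dione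
Product: 7 (2S,3S)-3-hydroxy-2-methyl-2-[(Z)-3-methyl-5-(trimethylsilyl)pent-2-en-4-yn-1-yl]cyclopentan-1-one
Conditions: (R)-2-methyl-CBS-oxazaborolidine (0.2 equiv), catecholborane, toluene, −78 °C
Reagents that add atoms: none
Why: Corey–Bakshi–Shibata reduction used as a desymmetrisation, in which the oxazaborolidine binds the carbonyl lone pair anti to the quaternary carbon and so selects the carbonyl group and face that give the (S)-carbinol, hydride enters from the side of the small methyl group, and this single event fixes C2 (OH cis to the chain, α) and the quaternary C1.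

Step 5
Reactants: 7 (2S,3S)-3-hydroxy-2-methyl-2-[(Z)-3-methyl-5-(trimethylsilyl)pent-2-en-4-yn-1-yl]cyclopentan-1-one
Product: 8 (2S,3S)-3-[(tert-butyldimethylsilyl)oxy]-2-methyl-2-[(Z)-3-methyl-5-(trimethylsilyl)pent-2-en-4-yn-1-yl]cyclopentan-1-one
Conditions: TBSOTf, 2,6-lutidine, CH2Cl2, 0 °C
Reagents that add atoms: tert-butyldimethylsilyl triflate, CC(C)(C)[Si](C)(C)OS(=O)(=O)C(F)(F)F
Why: Silylation with the silyl triflate and a hindered pyridine base protects the neopentyl C2 hydroxyl without touching the ketone, and the bulky group later helps to shield the α face of ring A.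

Step 6
Reactants: 8 (2S,3S)-3-[(tert-butyldimethylsilyl)oxy]-2-methyl-2-[(Z)-3-methyl-5-(trimethylsilyl)pent-2-en-4-yn-1-yl]cyclopentan-1-one
Product: 11 (2S,3S,5E)-3-[(tert-butyldimethylsilyl)oxy]-5-ethylidene-2-methyl-2-[(Z)-3-methyl-5-(trimethylsilyl)pent-2-en-4-yn-1-yl]cyclopentan-1-one, via lithium aldolate 9 (not isolated), via mesylate 10 (not isolated)
Conditions: LiN(iPr)2, THF, −78 °C; CH3CHO; MsCl, −78 to 0 °C; DBU, rt
Reagents that add atoms: acetaldehyde, CC=O
Why: Directed aldol addition, mesylation and E1cB elimination (an aldol condensation in one flask) work here because the ketone can enolise only towards C4 (C1 is quaternary), the two new centres of 9 vanish in the elimination, and the (E)-enone is the less crowded product.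

Step 7
Reactants: 11 (2S,3S,5E)-3-[(tert-butyldimethylsilyl)oxy]-5-ethylidene-2-methyl-2-[(Z)-3-methyl-5-(trimethylsilyl)pent-2-en-4-yn-1-yl]cyclopentan-1-one
Product: 13 (4S,5S)-4-[(tert-butyldimethylsilyl)oxy]-2-isopropyl-5-methyl-5-[(Z)-3-methyl-5-(trimethylsilyl)pent-2-en-4-yn-1-yl]cyclopent-1-en-1-yl triflate, via lithium enolate 12 (not isolated)
Conditions: Me2CuLi (from MeLi, CuI), Et2O, −78 to 0 °C; PhNTf2, THF, 0 °C to rt
Reagents that add atoms: lithium dimethylcuprate, [Li+].C[Cu-]C; N-phenylbis(trifluoromethanesulfonimide), O=S(=O)(N(c1ccccc1)S(=O)(=O)C(F)(F)F)C(F)(F)F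
Why: Conjugate addition of the Gilman cuprate turns the ethylidene group into isopropyl and gives the C4=C5 enolate regiospecifically, which is trapped on oxygen by the triflimide, and no stereocentre is formed.

Step 8
Reactants: 13 (4S,5S)-4-[(tert-butyldimethylsilyl)oxy]-2-isopropyl-5-methyl-5-[(Z)-3-methyl-5-(trimethylsilyl)pent-2-en-4-yn-1-yl]cyclopent-1-en-1-yl triflate
Product: 14 (4S,5S)-4-[(tert-butyldimethylsilyl)oxy]-2-isopropyl-5-methyl-5-[(Z)-3-methylpent-2-en-4-yn-1-yl]cyclopent-1-en-1-yl triflate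
Conditions: K2CO3 (0.2 equiv), MeOH, 0 °C
Reagents that add atoms: none
Why: Base-catalysed methanolysis cleaves only the alkynyl C–Si bond, while the enol triflate and the hindered secondary silyl ether should be inert at this temperature.

Step 9
Reactants: 14 (4S,5S)-4-[(tert-butyldimethylsilyl)oxy]-2-isopropyl-5-methyl-5-[(Z)-3-methylpent-2-en-4-yn-1-yl]cyclopent-1-en-1-yl triflate
Product: 16 (4S,5S)-4-[(tert-butyldimethylsilyl)oxy]-2-isopropyl-5-methyl-5-[(Z)-3-methyl-5-oxopent-2-en-1-yl]cyclopent-1-en-1-yl triflate, via dienylborane 15 (not isolated)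
Conditions: Cy2BH, THF, 0 °C; then H2O2, pH 7 phosphate buffer, 0 °C
Reagents that add atoms: hydrogen peroxide, OO
Why: Hydroboration–oxidation, in which the bulky dialkylborane adds only to the terminal alkyne with boron on C6 and the buffered oxidation gives a dienol that is protonated at C7, should yield the β,γ-unsaturated aldehyde with the (Z)-C8=C9 bond in place.

Step 10
Reactants: 16 (4S,5S)-4-[(tert-butyldimethylsilyl)oxy]-2-isopropyl-5-methyl-5-[(Z)-3-methyl-5-oxopent-2-en-1-yl]cyclopent-1-en-1-yl triflate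
Product: 18 2α-[(tert-butyldimethylsilyl)oxy]dauca-4,8-dien-6-ol (both C6 epimers), via alkenylchromium dichloride 17 (not isolated)
Conditions: CrCl2 (8 equiv), NiCl2 (2 mol %), DMF, rt, 0.003 M
Reagents that add atoms: none
Why: Zerovalent nickel (made from NiCl2 by divalent chromium) inserts into the C5–O bond of the enol triflate, the alkenyl group passes to trivalent chromium (17), this σ-organometal adds to the C6 aldehyde, and aqueous work-up frees the alcohol. The closest known reaction type is the intramolecular Nozaki–Hiyama–Kishi coupling of alkenyl triflates or iodides with aldehydes, a proven entry to medium rings. Ring B closes in a 7-exo-trig mode, helped by the (Z)-C8=C9 bond and the quaternary C1, which hold C6 close to C5. Because the C5–Cr bond lies in the plane of ring A, the new bond forms without choosing a face of C5, whereas a π-type closure (enolate, ene or dipolar cycloaddition) would be forced by the short (Z)-tether onto the C10 face and would give the wrong cis fusion. The only new stereocentre, C6, is not controlled and need not be, since step 11 erases it. The step needs chemoselectivity, which the substrate secures because only the C–OTf bond is activated, the alkenes and silyl ether are inert, and the neutral medium spares the isomerisation-prone aldehyde; it also needs cyclisation over oligomerisation, which the preorganised tether and high dilution secure.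

Step 11
Reactants: 18 2α-[(tert-butyldimethylsilyl)oxy]dauca-4,8-dien-6-ol (both C6 epimers)
Product: 19 2α-[(tert-butyldimethylsilyl)oxy]dauca-4,8-dien-6-one
Conditions: Dess–Martin periodinane, CH2Cl2, rt
Reagents that add atoms: none
Why: Dess–Martin oxidation converts both C6 epimers into one C4=C5 enone under non-basic conditions, which matters because base would pull the C8=C9 bond into conjugation through the acidic C7 hydrogens.

Step 12
Reactants: 19 2α-[(tert-butyldimethylsilyl)oxy]dauca-4,8-dien-6-one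
Product: 22 ring-C isoxazoline (O on C4β and N=C6; 5α-H; 2α-OTBS; C8=C9 retained), via oxime 20 (not isolated), via N-H dihydroisoxazole 21 (not isolated)
Conditions: NH2OH·HCl, NaOAc, EtOH, 78 °C
Reagents that add atoms: hydroxylamine hydrochloride, NO.Cl
Why: Condensation gives oxime 20, whose oxygen adds to C4 in a 5-endo conjugate addition (the classical isoxazoline synthesis from an enone and hydroxylamine), C10 on the α face tilts C7 down and the N–O arm up so that oxygen reaches C4 from the β face, and the tautomerisation of 21 must place hydrogen on the α face of C5 because the two five-membered rings A and C can only be cis-fused, which makes the A/B fusion trans.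

Step 13
Reactants: 22 ring-C isoxazoline (O on C4β and N=C6; 5α-H; 2α-OTBS; C8=C9 retained)
Product: 24 2α-[(tert-butyldimethylsilyl)oxy]-4β-hydroxy-5α-H-dauc-8-en-6-one, via hydroxy imine 23 (not isolated)
Conditions: Mo(CO)6, MeCN/H2O (15:1), 80 °C
Reagents that add atoms: water, O
Why: Reductive N–O cleavage of a 2-isoxazoline with Mo(CO)6 followed by hydrolysis of imine 23 is the standard unmasking of a β-hydroxy ketone, and the neutral medium should leave C4, C5 and the C8=C9 bond as they are.

Step 14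
Reactants: 24 2α-[(tert-butyldimethylsilyl)oxy]-4β-hydroxy-5α-H-dauc-8-en-6-one
Product: 25 2α-[(tert-butyldimethylsilyl)oxy]dauc-8-ene-4β,6α-diol
Conditions: Me4NBH(OAc)3, MeCN/AcOH (1:1), −30 °C
Reagents that add atoms: none
Why: Evans–Saksena reduction, in which the C4 hydroxyl replaces an acetate on boron and the bound hydride is delivered within the molecule to the β face of the C6 carbonyl group, should give the 4β,6α (1,3-anti) diol and override the shielding of that face by the C1 methyl group.

Step 15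
Reactants: 25 2α-[(tert-butyldimethylsilyl)oxy]dauc-8-ene-4β,6α-diol; 26 4-[(tert-butyldimethylsilyl)oxy]benzoic acid
Product: 27 6α-{4-[(tert-butyldimethylsilyl)oxy]benzoyloxy}-2α-[(tert-butyldimethylsilyl)oxy]dauc-8-en-4β-ol
Conditions: DCC, DMAP (0.2 equiv), CH2Cl2, rt
Reagents that add atoms: none
Why: Steglich esterification should acylate only the secondary C6 hydroxyl, because the tertiary C4 hydroxyl is too hindered for the acylpyridinium ion and C2 is still silylated.

Step 16
Reactants: 27 6α-{4-[(tert-butyldimethylsilyl)oxy]benzoyloxy}-2α-[(tert-butyldimethylsilyl)oxy]dauc-8-en-4β-ol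
Product: 28 target
Conditions: HF·pyridine, pyridine, THF, 0 °C to rt
Reagents that add atoms: none
Why: Fluoride-driven desilylation removes the aryl and the secondary silyl ether under mildly acidic conditions that avoid acyl migration and ester hydrolysis and leave all five stereocentres untouched, which gives the target.

Compound list
1 | (Z)-3-methylpent-2-en-4-yn-1-ol | C#C/C(C)=C\CO | starting material
2 | bis-silyl compound, trimethyl{[(Z)-3-methyl-5-(trimethylsilyl)pent-2-en-4-yn-1-yl]oxy}silane | C[Si](C)(C)C#C/C(C)=C\CO[Si](C)(C)C | intermediate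
3 | (Z)-3-methyl-5-(trimethylsilyl)pent-2-en-4-yn-1-ol | C[Si](C)(C)C#C/C(C)=C\CO | intermediate
4 | [(Z)-5-bromo-3-methylpent-3-en-1-yn-1-yl]trimethylsilane | C[Si](C)(C)C#C/C(C)=C\CBr | intermediate
5 | 2-methylcyclopentane-1,3-dione | CC1C(=O)CCC1=O | starting material
6 | 2-methyl-2-[(Z)-3-methyl-5-(trimethylsilyl)pent-2-en-4-yn-1-yl]cyclopentane-1,3-dione | C[Si](C)(C)C#C/C(C)=C\CC1(C)C(=O)CCC1=O | intermediate
7 | (2S,3S)-3-hydroxy-2-methyl-2-[(Z)-3-methyl-5-(trimethylsilyl)pent-2-en-4-yn-1-yl]cyclopentan-1-one | C[Si](C)(C)C#C/C(C)=C\C[C@]1(C)C(=O)CC[C@@H]1O | intermediate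
8 | (2S,3S)-3-[(tert-butyldimethylsilyl)oxy]-2-methyl-2-[(Z)-3-methyl-5-(trimethylsilyl)pent-2-en-4-yn-1-yl]cyclopentan-1-one | C[Si](C)(C)C#C/C(C)=C\C[C@]1(C)C(=O)CC[C@@H]1O[Si](C)(C)C(C)(C)C | intermediate
9 | lithium aldolate of 8 with acetaldehyde (1-oxidoethyl group on C4, new centres undefined) | C[Si](C)(C)C#C/C(C)=C\C[C@]1(C)C(=O)C(C(C)[O-])C[C@@H]1O[Si](C)(C)C(C)(C)C.[Li+] | intermediate
10 | mesylate of the aldol (new centres undefined) | C[Si](C)(C)C#C/C(C)=C\C[C@]1(C)C(=O)C(C(C)OS(C)(=O)=O)C[C@@H]1O[Si](C)(C)C(C)(C)C | intermediate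
11 | (2S,3S,5E)-3-[(tert-butyldimethylsilyl)oxy]-5-ethylidene-2-methyl-2-[(Z)-3-methyl-5-(trimethylsilyl)pent-2-en-4-yn-1-yl]cyclopentan-1-one | C[Si](C)(C)C#C/C(C)=C\C[C@]1(C)C(=O)/C(=C/C)C[C@@H]1O[Si](C)(C)C(C)(C)C | intermediate
12 | lithium enolate (C4=C5, isopropyl on C4) | C[Si](C)(C)C#C/C(C)=C\C[C@]1(C)C([O-])=C(C(C)C)C[C@@H]1O[Si](C)(C)C(C)(C)C.[Li+] | intermediate
13 | (4S,5S)-4-[(tert-butyldimethylsilyl)oxy]-2-isopropyl-5-methyl-5-[(Z)-3-methyl-5-(trimethylsilyl)pent-2-en-4-yn-1-yl]cyclopent-1-en-1-yl triflate | C[Si](C)(C)C#C/C(C)=C\C[C@]1(C)C(OS(=O)(=O)C(F)(F)F)=C(C(C)C)C[C@@H]1O[Si](C)(C)C(C)(C)C | intermediate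
14 | (4S,5S)-4-[(tert-butyldimethylsilyl)oxy]-2-isopropyl-5-methyl-5-[(Z)-3-methylpent-2-en-4-yn-1-yl]cyclopent-1-en-1-yl triflate | C#C/C(C)=C\C[C@]1(C)C(OS(=O)(=O)C(F)(F)F)=C(C(C)C)C[C@@H]1O[Si](C)(C)C(C)(C)C | intermediate
15 | (1E,3Z)-dienyl(dicyclohexyl)borane, boron on C6 | C1(CCCCC1)B(C1CCCCC1)/C=C/C(C)=C\C[C@]1(C)C(OS(=O)(=O)C(F)(F)F)=C(C(C)C)C[C@@H]1O[Si](C)(C)C(C)(C)C | intermediate
16 | (4S,5S)-4-[(tert-butyldimethylsilyl)oxy]-2-isopropyl-5-methyl-5-[(Z)-3-methyl-5-oxopent-2-en-1-yl]cyclopent-1-en-1-yl triflate | O=CC/C(C)=C\C[C@]1(C)C(OS(=O)(=O)C(F)(F)F)=C(C(C)C)C[C@@H]1O[Si](C)(C)C(C)(C)C | intermediate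
17 | alkenylchromium dichloride (CrCl2 group on C5 in place of the triflate) | O=CC/C(C)=C\C[C@]1(C)C([Cr](Cl)Cl)=C(C(C)C)C[C@@H]1O[Si](C)(C)C(C)(C)C | intermediate
18 | 2α-[(tert-butyldimethylsilyl)oxy]dauca-4,8-dien-6-ol (both C6 epimers) | CC1=CC[C@]2(C)C(C(O)C1)=C(C(C)C)C[C@@H]2O[Si](C)(C)C(C)(C)C | intermediate
19 | 2α-[(tert-butyldimethylsilyl)oxy]dauca-4,8-dien-6-one | CC1=CC[C@]2(C)C(C(=O)C1)=C(C(C)C)C[C@@H]2O[Si](C)(C)C(C)(C)C | intermediate
20 | oxime of 19 (C=N geometry mobile) | CC1=CC[C@]2(C)C(C(=NO)C1)=C(C(C)C)C[C@@H]2O[Si](C)(C)C(C)(C)C | intermediate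
21 | N-H dihydroisoxazole (O on C4β, C5=C6, NH on C6) | CC1=CC[C@]2(C)C3=C(C1)NO[C@@]3(C(C)C)C[C@@H]2O[Si](C)(C)C(C)(C)C | intermediate
22 | ring-C isoxazoline (O on C4β and N=C6; 5α-H; 2α-OTBS; C8=C9 retained) | CC1=CC[C@]2(C)[C@H]3C(C1)=NO[C@@]3(C(C)C)C[C@@H]2O[Si](C)(C)C(C)(C)C | intermediate
23 | 4β-hydroxy 6-imine | CC1=CC[C@]2(C)[C@@H](C(=N)C1)[C@](O)(C(C)C)C[C@@H]2O[Si](C)(C)C(C)(C)C | intermediate
24 | 2α-[(tert-butyldimethylsilyl)oxy]-4β-hydroxy-5α-H-dauc-8-en-6-one | CC1=CC[C@]2(C)[C@@H](C(=O)C1)[C@](O)(C(C)C)C[C@@H]2O[Si](C)(C)C(C)(C)C | intermediate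
25 | 2α-[(tert-butyldimethylsilyl)oxy]dauc-8-ene-4β,6α-diol | CC1=CC[C@]2(C)[C@@H]([C@@H](O)C1)[C@](O)(C(C)C)C[C@@H]2O[Si](C)(C)C(C)(C)C | intermediate
26 | 4-[(tert-butyldimethylsilyl)oxy]benzoic acid | O=C(O)c1ccc(O[Si](C)(C)C(C)(C)C)cc1 | starting material
27 | 6α-{4-[(tert-butyldimethylsilyl)oxy]benzoyloxy}-2α-[(tert-butyldimethylsilyl)oxy]dauc-8-en-4β-ol | CC1=CC[C@]2(C)[C@@H]([C@@H](OC(=O)c3ccc(O[Si](C)(C)C(C)(C)C)cc3)C1)[C@](O)(C(C)C)C[C@@H]2O[Si](C)(C)C(C)(C)C | intermediate
28 | target | CC1=CC[C@]2(C)[C@@H]([C@@H](OC(=O)c3ccc(O)cc3)C1)[C@](O)(C(C)C)C[C@@H]2O | target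

Total step count: 16. Longest linear sequence: 16 steps (1 to 28).

Steps most likely to fail

Step 12. Hydroxylamine may add to C4 through nitrogen instead of oxygen. The crowded oxime may also fail to close at the fully substituted C4, or the long heating may move the C8=C9 bond. The fallback sets out from 19 and comes back at 24, and replaces the conjugate addition by an epoxide and a hydride shift.
- Reagent-controlled 1,2-reduction with (S)-2-methyl-CBS-oxazaborolidine and catecholborane should give the 6β-allylic alcohol F1.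
- VO(acac)2 and tBuOOH should epoxidise only the allylic C4=C5 bond, on the hydroxyl (β) side, to give the 4β,5β-epoxy-6β-alcohol F2.
- Me3SiOTf and iPr2NEt should open the C5–O bond with a 1,2-hydride shift from C6 to the α face of C5 (a non-aldol aldol rearrangement, inversion at C5), giving the O4-trimethylsilyl ketone F3.
- Citric acid in MeOH then frees 24.

Step 10. Insertion into the hindered, fully substituted enol triflate may be slow. In that case reduction of the C–O bond, isomerisation of the aldehyde or oligomerisation could take over. The fallback sets out from 16 and comes back at 19, and closes the same bond by a pericyclic reaction.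
- Pd(OAc)2, PPh3, HCO2H and Et3N should reduce the triflate to the cyclopentene aldehyde F4.
- Me2AlCl should bring about an intramolecular carbonyl-ene reaction that moves the isopropyl methine hydrogen to oxygen and gives the cis-fused isopropylidene alcohol F5.
- Dess–Martin oxidation should give the deconjugated ketone F6.
- A trace of TsOH should shift the tetrasubstituted C4=C11 bond into conjugation, which erases C5 and gives 19.

Step 14. Ligand exchange at the hindered tertiary C4 hydroxyl may be too slow, so undirected hydride delivery from the open α face would prevail. The fallback sets out from 24 and comes back at 27, and uses that bias instead.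
- NaBH4 with CeCl3 in MeOH should give the 4β,6β-diol F7.
- A Mitsunobu esterification (PPh3, DIAD) with acid 26 should invert C6 and install the ester in the same operation, giving 27.

Further compounds
F1 | step 12 | 2α-[(tert-butyldimethylsilyl)oxy]dauca-4,8-dien-6β-ol | CC1=CC[C@]2(C)C([C@H](O)C1)=C(C(C)C)C[C@@H]2O[Si](C)(C)C(C)(C)C
F2 | step 12 | 2α-[(tert-butyldimethylsilyl)oxy]-4β,5β-epoxydauc-8-en-6β-ol | CC1=CC[C@]2(C)[C@@]3([C@H](O)C1)O[C@@]3(C(C)C)C[C@@H]2O[Si](C)(C)C(C)(C)C
F3 | step 12 | 2α-[(tert-butyldimethylsilyl)oxy]-4β-[(trimethylsilyl)oxy]-5α-H-dauc-8-en-6-one | CC1=CC[C@]2(C)[C@@H](C(=O)C1)[C@](O[Si](C)(C)C)(C(C)C)C[C@@H]2O[Si](C)(C)C(C)(C)C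
F4 | step 10 | (Z)-5-{(1R,5S)-5-[(tert-butyldimethylsilyl)oxy]-3-isopropyl-1-methylcyclopent-2-en-1-yl}-3-methylpent-3-enal | O=CC/C(C)=C\C[C@]1(C)C=C(C(C)C)C[C@@H]1O[Si](C)(C)C(C)(C)C
F5 | step 10 | cis-fused 2α-[(tert-butyldimethylsilyl)oxy]-5β-H-dauca-4(11),8-dien-6-ol (C6 undefined) | CC1=CC[C@]2(C)[C@H](C(O)C1)C(=C(C)C)C[C@@H]2O[Si](C)(C)C(C)(C)C
F6 | step 10 | cis-fused 2α-[(tert-butyldimethylsilyl)oxy]-5β-H-dauca-4(11),8-dien-6-one | CC1=CC[C@]2(C)[C@H](C(=O)C1)C(=C(C)C)C[C@@H]2O[Si](C)(C)C(C)(C)C
F7 | step 14 | 2α-[(tert-butyldimethylsilyl)oxy]dauc-8-ene-4β,6β-diol | CC1=CC[C@]2(C)[C@@H]([C@H](O)C1)[C@](O)(C(C)C)C[C@@H]2O[Si](C)(C)C(C)(C)C
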